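**Strategy**

Numbering follows the germacrane skeleton (ten-membered carbocycle C1–C10, lactone O on C6, C11 on C7). The route rests on reading the C3(OAc)–C4(CH3)=C5 allyl unit of this ring as an opened cyclopropane: C4 is a dibromocarbene carbon inserted into a C3–C5 bond of a nine-membered ring. Silver-assisted disrotatory opening of the gem-dibromobicyclo[7.1.0]decene 19 should expand the carbocycle by one carbon and, in the same operation, install the C3 acetate and the E C4=C5 bond, leaving a vinyl bromide for methylation. Precursor 19 is a lactone-fused Z-cyclononene carrying a cis-fused CBr2 cyclopropane, assembled from a chiral butenolide by conjugate addition, Wittig olefination and ring-closing metathesis.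

Key step: step 13

Remark: atom labels C1–C15 below are the germacrane positions defined above; the L-fructose-derived enantiomer of the Shi ketone is assumed to be purchasable.

**Route**

Step 1
Reactants: 1 (S)-5-(hydroxymethyl)furan-2(5H)-one
Product: 2 (S)-5-{[(triethylsilyl)oxy]methyl}furan-2(5H)-one
Conditions: Et3SiCl, imidazole, CH2Cl2, 0 °C
Reagents that add atoms: chlorotriethylsilane, CC[Si](Cl)(CC)CC
Why: Imidazole-mediated silylation of the primary alcohol leaves the butenolide and its stereocentre (C6 of the target) untouched and provides the group that shields one face in step 2.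

Step 2
Reactants: 2 (S)-5-{[(triethylsilyl)oxy]methyl}furan-2(5H)-one; 3 prenylmagnesium chloride
Product: 5 (4S,5S)-4-(3-methylbut-2-en-1-yl)-5-{[(triethylsilyl)oxy]methyl}oxolan-2-one, via silyl ketene acetal 4 (not isolated)
Conditions: 3, CuBr·SMe2 (1 equiv), TMSCl, THF, −78 °C; aq. NH4Cl
Reagents that add atoms: prenylmagnesium chloride, CC(C)=CC[Mg]Cl
Why: TMSCl-accelerated conjugate addition of the allylic copper reagent should occur anti to the silyloxymethyl group, setting C7 trans to C6, with the prenyl group transferred through its unsubstituted terminus.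

Step 3
Reactants: 5 (4S,5S)-4-(3-methylbut-2-en-1-yl)-5-{[(triethylsilyl)oxy]methyl}oxolan-2-one
Product: 7 (3S,4S,5S)-3-methyl-4-(3-methylbut-2-en-1-yl)-5-{[(triethylsilyl)oxy]methyl}oxolan-2-one, via lithium enolate 6 (not isolated)
Conditions: LiN(i-Pr)2, THF, −78 °C; MeI
Reagents that add atoms: iodomethane, CI
Why: Lactone enolate alkylation introduces the C11 methyl group, mainly anti to the neighbouring prenyl group; the ratio does not matter because both epimers converge in step 4.

Step 4
Reactants: 7 (3S,4S,5S)-3-methyl-4-(3-methylbut-2-en-1-yl)-5-{[(triethylsilyl)oxy]methyl}oxolan-2-one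
Product: 9 (3R,4S,5S)-3-methyl-4-(3-methylbut-2-en-1-yl)-5-{[(triethylsilyl)oxy]methyl}oxolan-2-one, via lithium enolate 8 (not isolated)
Conditions: LiN(i-Pr)2, THF, −78 °C; then AcOH in THF, −78 °C
Reagents that add atoms: none
Why: Either C11 epimer gives the same planar enolate 8, and kinetic protonation on the face anti to the adjacent C7 side chain should place the methyl cis to it, the contra-thermodynamic (11R) configuration of the target (stereoconvergent enolate protonation).

Step 5
Reactants: 9 (3R,4S,5S)-3-methyl-4-(3-methylbut-2-en-1-yl)-5-{[(triethylsilyl)oxy]methyl}oxolan-2-one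
Product: 10 (3R,4S,5S)-4-{[(2S)-3,3-dimethyloxiran-2-yl]methyl}-3-methyl-5-{[(triethylsilyl)oxy]methyl}oxolan-2-one
Conditions: ent-Shi ketone (0.3 equiv), Oxone (2KHSO5·KHSO4·K2SO4), K2CO3, Bu4NHSO4, MeCN/DMM/aq. buffer, 0 °C
Reagents that add atoms: potassium peroxymonosulfate KHSO5, [K+].[O-]S(=O)(=O)OO
Why: Shi asymmetric epoxidation of the only alkene (trisubstituted) is reagent-controlled; the enantiomeric ketone is chosen to give the (S)-epoxide, which fixes C9 with its oxygen and masks the prenyl group against the carbene of step 8.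

Step 6
Reactants: 10 (3R,4S,5S)-4-{[(2S)-3,3-dimethyloxiran-2-yl]methyl}-3-methyl-5-{[(triethylsilyl)oxy]methyl}oxolan-2-one
Product: 11 (2S,3S,4R)-3-{[(2S)-3,3-dimethyloxiran-2-yl]methyl}-4-methyl-5-oxooxolane-2-carbaldehyde
Conditions: (COCl)2, DMSO, CH2Cl2, −78 to −30 °C; Et3N
Reagents that add atoms: none
Why: Under Swern conditions primary triethylsilyl ethers are oxidised directly to aldehydes, which saves a separate desilylation; the cold amine quench limits epimerisation at the α-acyloxy carbon.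

Step 7
Reactants: 11 (2S,3S,4R)-3-{[(2S)-3,3-dimethyloxiran-2-yl]methyl}-4-methyl-5-oxooxolane-2-carbaldehyde; 12 [2-(1,3-dioxolan-2-yl)ethyl]triphenylphosphonium bromide
Product: 13 (3R,4S,5R)-5-[(1Z)-3-(1,3-dioxolan-2-yl)prop-1-en-1-yl]-4-{[(2S)-3,3-dimethyloxiran-2-yl]methyl}-3-methyloxolan-2-one
Conditions: 12, NaN(SiMe3)2, THF, 0 °C; then 11, −78 °C to rt
Reagents that add atoms: [2-(1,3-dioxolan-2-yl)ethyl]triphenylphosphonium bromide, [Br-].C1COC(O1)CC[P+](c2ccccc2)(c3ccccc3)c4ccccc4
Why: Wittig olefination with a non-stabilised ylide under salt-free conditions should give the Z C5=C3 alkene; the dioxolane carries C1 as a masked aldehyde so that no second alkene competes in step 8.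

Step 8
Reactants: 13 (3R,4S,5R)-5-[(1Z)-3-(1,3-dioxolan-2-yl)prop-1-en-1-yl]-4-{[(2S)-3,3-dimethyloxiran-2-yl]methyl}-3-methyloxolan-2-one
Product: 14 (3R,4S,5S)-5-[(1S,3S)-2,2-dibromo-3-(1,3-dioxolan-2-ylmethyl)cyclopropyl]-4-{[(2S)-3,3-dimethyloxiran-2-yl]methyl}-3-methyloxolan-2-one
Conditions: PhHgCBr3, benzene, 80 °C
Reagents that add atoms: phenyl(tribromomethyl)mercury PhHgCBr3, BrC(Br)(Br)[Hg]c1ccccc1
Why: Neutral thermal dibromocarbene transfer to the only alkene is stereospecific (cis cyclopropane from the Z alkene), and with H6 eclipsing the double bond (A(1,3) strain) the carbene should add anti to the branched C6–C7 bond, on the side of the ring oxygen, giving the (3S,5S) cyclopropane.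

Step 9
Reactants: 14 (3R,4S,5S)-5-[(1S,3S)-2,2-dibromo-3-(1,3-dioxolan-2-ylmethyl)cyclopropyl]-4-{[(2S)-3,3-dimethyloxiran-2-yl]methyl}-3-methyloxolan-2-one
Product: 16 (3R,4S,5S)-5-[(1S,3S)-2,2-dibromo-3-(2-oxoethyl)cyclopropyl]-4-[(2S)-2-hydroxy-3-methylbut-3-en-1-yl]-3-methyloxolan-2-one, via silyl ether aldehyde 15 (not isolated)
Conditions: TMSOTf (3 equiv), 2,6-lutidine, CH2Cl2, −78 to 0 °C; H2O; then 1 M HCl, THF, 0 °C
Reagents that add atoms: water, O
Why: TMSOTf/2,6-lutidine effects both the known isomerisation of a trisubstituted epoxide to the silyl ether of the secondary allylic alcohol (C10–O cleavage, loss of a methyl proton, C9 configuration retained) and the known lutidine-assisted cleavage of a dioxolane acetal to the aldehyde on adding water; dilute acid then removes the silyl group.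

Step 10
Reactants: 16 (3R,4S,5S)-5-[(1S,3S)-2,2-dibromo-3-(2-oxoethyl)cyclopropyl]-4-[(2S)-2-hydroxy-3-methylbut-3-en-1-yl]-3-methyloxolan-2-one
Product: 17 (3R,4S,5S)-5-[(1S,3S)-2,2-dibromo-3-(prop-2-en-1-yl)cyclopropyl]-4-[(2S)-2-hydroxy-3-methylbut-3-en-1-yl]-3-methyloxolan-2-one
Conditions: Ph3PCH3Br, NaN(SiMe3)2, THF, 0 °C; then 16, −78 to 0 °C
Reagents that add atoms: methyltriphenylphosphonium bromide, C[P+](c1ccccc1)(c1ccccc1)c1ccccc1.[Br-]
Why: Wittig methylenation of the aldehyde at low temperature is faster than enolisation or attack on the lactone and provides the terminal C1 alkene.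

Step 11
Reactants: 17 (3R,4S,5S)-5-[(1S,3S)-2,2-dibromo-3-(prop-2-en-1-yl)cyclopropyl]-4-[(2S)-2-hydroxy-3-methylbut-3-en-1-yl]-3-methyloxolan-2-one
Product: 18 (2S)-1-{(2S,3S,4R)-2-[(1S,3S)-2,2-dibromo-3-(prop-2-en-1-yl)cyclopropyl]-4-methyl-5-oxooxolan-3-yl}-3-methylbut-3-en-2-yl acetate
Conditions: Ac2O, pyridine, DMAP (cat.), CH2Cl2, 0 °C
Reagents that add atoms: acetic anhydride, CC(=O)OC(C)=O
Why: DMAP-catalysed acetylation installs the C9 acetate of the target and blocks the hydroxyl against transannular participation in step 13.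

Step 12
Reactants: 18 (2S)-1-{(2S,3S,4R)-2-[(1S,3S)-2,2-dibromo-3-(prop-2-en-1-yl)cyclopropyl]-4-methyl-5-oxooxolan-3-yl}-3-methylbut-3-en-2-yl acetate
Product: 19 tricyclic dibromide: nine-membered carbocycle C1–C2–C3–C5–C6–C7–C8–C9–C10 with Z C1=C10 (CH3 on C10), OAc on C9, cis-fused cyclopropane C3–C4–C5 (C4 = CBr2), trans-fused α-methyl-γ-lactone at C6/C7; (3S,5S,6S,7S,9S,11R)
Conditions: second-generation Hoveyda–Grubbs catalyst (10 mol%), toluene (1 mM), 80 °C
Reagents that add atoms: none
Why: Ring-closing metathesis between the vinyl and isopropenyl groups closes the nine-membered ring, whose size forces the Z geometry of the new trisubstituted C1=C10 bond; the cis cyclopropane and the lactone hold the two chains close.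

Step 13
Reactants: 19 tricyclic dibromide (gem-dibromobicyclo[7.1.0]decene fused to the lactone)
Product: 20 (3R,3aS,5S,6Z,9S,10Z,11aS)-10-bromo-3,6-dimethyl-2-oxo-2,3,3a,4,5,8,9,11a-octahydrocyclodeca[b]furan-5,9-diyl diacetate (C4 bromide; C3 and C6 trans across C4=C5)
Conditions: AgOAc (3 equiv), AcOH, 50 °C, dark
Reagents that add atoms: silver acetate AgOAc, CC(=O)[O-].[Ag+]
Why: The silver ion removes the exo bromide of the cis-fused CBr2 cyclopropane (the one anti to the ring chain) while the C3–C5 bond opens in a disrotatory two-electron electrocyclic process in which the ring bonds C3–C2 and C5–C6, trans to the leaving group, rotate outward, so that C4 enters the ring and the nine-membered carbocycle becomes ten-membered with a ring-trans C4=C5 bond carrying the remaining bromine. The closest known reaction type is the silver-assisted solvolytic ring expansion of gem-dibromobicyclo[n.1.0]alkanes to 2-bromocycloalk-2-enyl acetates or ethers, which gives trans-cycloalkenes in medium rings. No new ring is closed: the existing carbocycle is enlarged by cleavage of the shared C3–C5 bond, and the lactone is untouched. The new stereocentre C3 is controlled by the (3S,5S) cyclopropane configuration from step 8: acetate should enter at C3 on the outer face of the developing allyl cation, the face from which bromide left, because the inner face is covered by the rest of the ring, and this corresponds to (3S). The step needs exo over endo ionisation, secured by a ring large enough for outward rotation, and capture at C3 instead of C5, secured by the acyloxy-bearing C6 next to C5, which destabilises positive charge there and shields it. The Z C1=C10 alkene, the C9 acetate and the epimerisable C11 centre should not be affected by AgOAc in AcOH.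

Step 14
Reactants: 20 (3R,3aS,5S,6Z,9S,10Z,11aS)-10-bromo-3,6-dimethyl-2-oxo-2,3,3a,4,5,8,9,11a-octahydrocyclodeca[b]furan-5,9-diyl diacetate
Product: 21 (3R,3aS,5S,6Z,9S,10E,11aS)-3,6,10-trimethyl-2-oxo-2,3,3a,4,5,8,9,11a-octahydrocyclodeca[b]furan-5,9-diyl diacetate (target)
Conditions: Me2Zn, Pd(P(t-Bu)3)2 (5 mol%), THF, 0 °C to rt
Reagents that add atoms: dimethylzinc, C[Zn]C
Why: Negishi cross-coupling of the alkenyl bromide proceeds with retention of double-bond geometry, and fast oxidative addition and transmetalation with the bulky phosphine catalyst at room temperature should outpace ionisation of the allylic acetates.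

**Compound list**

1 | (S)-5-(hydroxymethyl)furan-2(5H)-one | OC[C@H]1OC(=O)C=C1 | starting material
2 | (S)-5-{[(triethylsilyl)oxy]methyl}furan-2(5H)-one | CC[Si](CC)(CC)OC[C@H]1OC(=O)C=C1 | intermediate
3 | prenylmagnesium chloride, (3-methylbut-2-en-1-yl)magnesium chloride | CC(C)=CC[Mg]Cl | starting material
4 | trimethylsilyl ketene acetal of 5 (2-trimethylsilyloxy-4,5-dihydrofuran, 4S,5S) | CC(C)=CC[C@@H]1[C@@H](CO[Si](CC)(CC)CC)OC(O[Si](C)(C)C)=C1 | intermediate (not isolated)
5 | (4S,5S)-4-(3-methylbut-2-en-1-yl)-5-{[(triethylsilyl)oxy]methyl}oxolan-2-one | CC(C)=CC[C@@H]1[C@@H](CO[Si](CC)(CC)CC)OC(=O)C1 | intermediate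
6 | lithium enolate of 5 | CC(C)=CC[C@@H]1[C@@H](CO[Si](CC)(CC)CC)OC([O-])=C1.[Li+] | intermediate (not isolated)
7 | (3S,4S,5S)-3-methyl-4-(3-methylbut-2-en-1-yl)-5-{[(triethylsilyl)oxy]methyl}oxolan-2-one (methyl trans to prenyl) | CC(C)=CC[C@@H]1[C@@H](CO[Si](CC)(CC)CC)OC(=O)[C@H]1C | intermediate
8 | lithium enolate of 7 | CC(C)=CC[C@@H]1[C@@H](CO[Si](CC)(CC)CC)OC([O-])=C1C.[Li+] | intermediate (not isolated)
9 | (3R,4S,5S)-3-methyl-4-(3-methylbut-2-en-1-yl)-5-{[(triethylsilyl)oxy]methyl}oxolan-2-one (methyl cis to prenyl) | CC(C)=CC[C@@H]1[C@@H](CO[Si](CC)(CC)CC)OC(=O)[C@@H]1C | intermediate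
10 | (3R,4S,5S)-4-{[(2S)-3,3-dimethyloxiran-2-yl]methyl}-3-methyl-5-{[(triethylsilyl)oxy]methyl}oxolan-2-one | CC1(C)O[C@H]1C[C@@H]2[C@@H](CO[Si](CC)(CC)CC)OC(=O)[C@@H]2C | intermediate
11 | (2S,3S,4R)-3-{[(2S)-3,3-dimethyloxiran-2-yl]methyl}-4-methyl-5-oxooxolane-2-carbaldehyde | CC1(C)O[C@H]1C[C@@H]2[C@@H](C=O)OC(=O)[C@@H]2C | intermediate
12 | [2-(1,3-dioxolan-2-yl)ethyl]triphenylphosphonium bromide | [Br-].C1COC(O1)CC[P+](c2ccccc2)(c3ccccc3)c4ccccc4 | starting material
13 | (3R,4S,5R)-5-[(1Z)-3-(1,3-dioxolan-2-yl)prop-1-en-1-yl]-4-{[(2S)-3,3-dimethyloxiran-2-yl]methyl}-3-methyloxolan-2-one | CC1(C)O[C@H]1C[C@@H]2[C@@H](/C=C\CC3OCCO3)OC(=O)[C@@H]2C | intermediate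
14 | (3R,4S,5S)-5-[(1S,3S)-2,2-dibromo-3-(1,3-dioxolan-2-ylmethyl)cyclopropyl]-4-{[(2S)-3,3-dimethyloxiran-2-yl]methyl}-3-methyloxolan-2-one | CC1(C)O[C@H]1C[C@@H]2[C@@H]([C@@H]3[C@H](CC4OCCO4)C3(Br)Br)OC(=O)[C@@H]2C | intermediate
15 | trimethylsilyl ether of 16 (C9–OSiMe3, free aldehyde) | CC(=C)[C@@H](O[Si](C)(C)C)C[C@@H]1[C@@H]([C@@H]2[C@H](CC=O)C2(Br)Br)OC(=O)[C@@H]1C | intermediate (not isolated)
16 | (3R,4S,5S)-5-[(1S,3S)-2,2-dibromo-3-(2-oxoethyl)cyclopropyl]-4-[(2S)-2-hydroxy-3-methylbut-3-en-1-yl]-3-methyloxolan-2-one | CC(=C)[C@@H](O)C[C@@H]1[C@@H]([C@@H]2[C@H](CC=O)C2(Br)Br)OC(=O)[C@@H]1C | intermediate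
17 | (3R,4S,5S)-5-[(1S,3S)-2,2-dibromo-3-(prop-2-en-1-yl)cyclopropyl]-4-[(2S)-2-hydroxy-3-methylbut-3-en-1-yl]-3-methyloxolan-2-one | CC(=C)[C@@H](O)C[C@@H]1[C@@H]([C@@H]2[C@H](CC=C)C2(Br)Br)OC(=O)[C@@H]1C | intermediate
18 | (2S)-1-{(2S,3S,4R)-2-[(1S,3S)-2,2-dibromo-3-(prop-2-en-1-yl)cyclopropyl]-4-methyl-5-oxooxolan-3-yl}-3-methylbut-3-en-2-yl acetate | CC(=C)[C@@H](OC(C)=O)C[C@@H]1[C@@H]([C@@H]2[C@H](CC=C)C2(Br)Br)OC(=O)[C@@H]1C | intermediate
19 | tricyclic dibromide: Z-cyclononene (C1=C10, CH3 on C10, OAc on C9) with cis-fused CBr2 cyclopropane (C3–C4–C5) and trans-fused α-methyl-γ-lactone at C6/C7; (3S,5S,6S,7S,9S,11R) | CC(=O)O[C@H]1C[C@@H]2[C@@H]([C@@H]3[C@H](C/C=C\1C)C3(Br)Br)OC(=O)[C@@H]2C | intermediate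
20 | (3R,3aS,5S,6Z,9S,10Z,11aS)-10-bromo-3,6-dimethyl-2-oxo-2,3,3a,4,5,8,9,11a-octahydrocyclodeca[b]furan-5,9-diyl diacetate | CC(=O)O[C@H]1C[C@@H]2[C@@H](/C=C(\Br)[C@@H](OC(C)=O)C/C=C\1C)OC(=O)[C@@H]2C | intermediate
21 | (3R,3aS,5S,6Z,9S,10E,11aS)-3,6,10-trimethyl-2-oxo-2,3,3a,4,5,8,9,11a-octahydrocyclodeca[b]furan-5,9-diyl diacetate | CC(=O)O[C@H]1C[C@@H]2[C@@H](/C=C(\C)[C@@H](OC(C)=O)C/C=C\1C)OC(=O)[C@@H]2C | target

**Step count**

Total steps: 14. Longest linear sequence: 14 steps (from 1).

**Steps most likely to fail**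

1. Step 13 (key step). Ionisation of the endo bromide with inward rotation, or acetate capture on the inner face of the allyl cation, would erode the C3 configuration and the C4=C5 geometry. The fallback keeps the same one-carbon ring expansion but makes C3 stereoconvergent; it does not correct a ring-cis C4=C5 bond. It sets out from 19: AgClO4 in aqueous acetone should give the ring-expanded 4-bromo allylic alcohol as a C3 epimer mixture, shown as the (3R)-bromo alcohol F1. Dess–Martin periodinane oxidises both epimers to the single 4-bromo-3-oxo enone F2. (R)-Me-CBS oxazaborolidine with catecholborane then reduces it under reagent control to the (3S)-bromo alcohol F3. Ac2O/pyridine/DMAP returns to 20.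

2. Step 12. Cyclisation of the C1 alkylidene onto the hindered, acetoxy-substituted 1,1-disubstituted alkene may be slow, so that intermolecular metathesis to dimers and oligomers takes over. The fallback sets out from 17: Dess–Martin oxidation gives the isopropenyl ketone F4. Ring-closing metathesis of this dienone (second-generation Hoveyda–Grubbs catalyst) gives the tricyclic 2-methylcyclononenone F5, in which C9 is planar and the conjugated product alkene resists ring reopening. (R)-Me-CBS reduction sets C9 under reagent control to give the (9S)-allylic alcohol F6, and acetylation returns to 19.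

3. Step 8. Facial selectivity of the carbene addition may be poor, because only the allylic C6 centre differentiates the two faces of the Z alkene. The fallback sets out from 13: aminolysis of the lactone with pyrrolidine gives the γ-hydroxy pyrrolidine amide F7 with a free C6 hydroxyl. Dibromocarbene addition under phase-transfer conditions (CHBr3, 50% aq. NaOH, BnEt3NCl), directed syn to the allylic hydroxyl, gives the dibromocyclopropyl hydroxy amide F8. Warming with AcOH in toluene closes the lactone again and returns to 14.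

Further compounds
F1 | step 13 | (3R)-4-bromo-3-hydroxy ring-expanded lactone (C3 epimer of F3, C9 acetate retained) | CC(=O)O[C@H]1C[C@@H]2[C@@H](/C=C(\Br)[C@H](O)C/C=C\1C)OC(=O)[C@@H]2C
F2 | step 13 | 4-bromo-3-oxo enone (C3 ketone, C9 acetate) | CC(=O)O[C@H]1C[C@@H]2[C@@H](/C=C(\Br)C(=O)C/C=C\1C)OC(=O)[C@@H]2C
F3 | step 13 | (3S)-4-bromo-3-hydroxy ring-expanded lactone (C9 acetate) | CC(=O)O[C@H]1C[C@@H]2[C@@H](/C=C(\Br)[C@@H](O)C/C=C\1C)OC(=O)[C@@H]2C
F4 | step 12 | isopropenyl ketone (C9 ketone of 17) | CC(=C)C(=O)C[C@@H]1[C@@H]([C@@H]2[C@H](CC=C)C2(Br)Br)OC(=O)[C@@H]1C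
F5 | step 12 | tricyclic 2-methylcyclononenone (C9 ketone, Z C1=C10) | O=C1C[C@@H]2[C@@H]([C@@H]3[C@H](C/C=C\1C)C3(Br)Br)OC(=O)[C@@H]2C
F6 | step 12 | tricyclic (9S)-allylic alcohol (deacetyl 19) | O[C@H]1C[C@@H]2[C@@H]([C@@H]3[C@H](C/C=C\1C)C3(Br)Br)OC(=O)[C@@H]2C
F7 | step 8 | γ-hydroxy pyrrolidine amide from 13 (free C6 hydroxyl, Z alkene) | CC1(C)O[C@H]1C[C@@H]([C@@H](C)C(=O)N2CCCC2)[C@H](O)/C=C\CC3OCCO3
F8 | step 8 | dibromocyclopropyl γ-hydroxy pyrrolidine amide | CC1(C)O[C@H]1C[C@@H]([C@@H](C)C(=O)N2CCCC2)[C@H](O)[C@@H]3[C@H](CC4OCCO4)C3(Br)Br
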